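**Retrosynthetic overview**
1. Target = (4E,6S,9S,13R,15S)-15-acetoxy-6,9-epoxyjatropha-1,4-diene-3,14-dione; the C15 acetate and the C14 ketone are installed last from a 14,15-diol carried as an acetonide.
2. The twelve-membered ring is closed last by ring-closing metathesis at C11=C12, followed by alkene hydrogenation; C4=C5 is then formed by dehydrating the aldol inside the ring.
3. Key union: intermolecular lithium-enolate aldol between C4 of the West cyclopentenone 24 and the C5 aldehyde of the East oxolane 9.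
4. West fragment (five-membered ring, made first, from a chiral cyclopentenyl acetate): the C3 silyl ether directs 1,2-addition to set C15; a Brown crotylation sets C13.
5. East fragment (oxolane ring, made second, from geranyl acetate): Brown prenylation sets C9 and the C10 quaternary carbon; Sharpless epoxidation with 5-exo ring closure sets C6.

Assumption: geranyl acetate, (1S,4R)-cis-4-acetoxycyclopent-2-en-1-ol and the α-pinene-derived Ipc boranes are taken as commercial; macrocycles are named with jatrophane numbering (five-membered ring = C15, C1, C2, C3, C4; chain C5–C14; ether oxygen between C6 and C9; methyls on C2, C6, C10, C10, C13). The route is a plan and has not been run; the C14 carbinol configuration is immaterial because it is oxidised in step 25.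

**East fragment**

Step 1
Reactants: 1 geranyl acetate [(2E)-3,7-dimethylocta-2,6-dien-1-yl acetate]
Product: 2 (2E)-5-(3,3-dimethyloxiran-2-yl)-3-methylpent-2-en-1-yl acetate (racemic at the epoxide)
Conditions: mCPBA (1.05 equiv), NaHCO3, CH2Cl2, 0 °C
Reagents that add atoms: 3-chloroperbenzoic acid, OOC(=O)c1cccc(Cl)c1
Why: Prilezhaev epoxidation selects the electron-rich 6,7-olefin because the 2,3-olefin is deactivated by the allylic acetate, and the epoxide stereocentre is destroyed in step 2.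

Step 2
Reactants: 2 (2E)-5-(3,3-dimethyloxiran-2-yl)-3-methylpent-2-en-1-yl acetate
Product: 3 (2E)-3-methyl-6-oxohex-2-en-1-yl acetate
Conditions: H5IO6, THF/H2O, 0 °C → rt
Reagents that add atoms: none
Why: Periodic acid opens the epoxide and cleaves the resulting glycol (Malaprade-type cleavage), giving the C9 aldehyde with the E-trisubstituted olefin and acetate untouched.

Step 3
Reactants: 3 (2E)-3-methyl-6-oxohex-2-en-1-yl acetate
Product: 5 (2E,6S)-6-hydroxy-3,7,7-trimethylnona-2,8-dien-1-yl acetate, via borinate ester 4 (not isolated)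
Conditions: (+)-Ipc2BH [from (−)-α-pinene], 3-methylbuta-1,2-diene, THF, −25 → 0 °C; then 3, Et2O, −78 °C; NaBO3·4H2O, THF/H2O, rt
Reagents that add atoms: B-(3-methylbut-2-en-1-yl)diisopinocampheylborane, made in the flask from (+)-Ipc2BH and 3-methylbuta-1,2-diene (CC(C)=C=C), CC(C)=CCB([C@H]1C[C@H]2C[C@@H]([C@@H]1C)C2(C)C)[C@H]1C[C@H]2C[C@@H]([C@@H]1C)C2(C)C
Why: Brown reverse prenylation (carbonyl allylation through a chair transition state with γ-attack) builds the C10 quaternary carbon, and the (−)-α-pinene-derived reagent attacks the Re face of the aldehyde to give the (S)-carbinol (C9).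

Step 4
Reactants: 5 (2E,6S)-6-hydroxy-3,7,7-trimethylnona-2,8-dien-1-yl acetate
Product: 6 (2E,6S)-3,7,7-trimethylnona-2,8-diene-1,6-diol
Conditions: K2CO3, MeOH, rt
Reagents that add atoms: none
Why: Base-catalysed transesterification frees the allylic alcohol needed to direct the epoxidation, with no stereocentre affected.

Step 5
Reactants: 6 (2E,6S)-3,7,7-trimethylnona-2,8-diene-1,6-diol
Product: 8 (1R)-1-[(2S,5S)-2-methyl-5-(2-methylbut-3-en-2-yl)oxolan-2-yl]ethane-1,2-diol, via epoxy diol 7 (not isolated)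
Conditions: Ti(OiPr)4, D-(−)-diethyl tartrate, t-BuOOH, 4 Å MS, CH2Cl2, −20 °C; then CSA (cat.), 0 °C → rt
Reagents that add atoms: tert-butyl hydroperoxide, CC(C)(C)OO
Why: Sharpless asymmetric epoxidation with D-(−)-tartrate gives the (2R,3R)-epoxy alcohol by reagent control, and the C9 hydroxyl then opens it 5-exo at the tertiary carbon with inversion, setting (6S) and the trans-2,5-disubstituted oxolane.

Step 6
Reactants: 8 (1R)-1-[(2S,5S)-2-methyl-5-(2-methylbut-3-en-2-yl)oxolan-2-yl]ethane-1,2-diol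
Product: 9 (2S,5S)-2-methyl-5-(2-methylbut-3-en-2-yl)oxolane-2-carbaldehyde
Conditions: NaIO4, THF/pH 7 buffer, 0 °C
Reagents that add atoms: none
Why: Malaprade glycol cleavage releases the non-enolisable C5 aldehyde without touching the quaternary C6 centre or the vinyl group.

**West fragment**

Step 7
Reactants: 10 (1S,4R)-cis-4-acetoxycyclopent-2-en-1-ol
Product: 11 (1R,4S)-4-[(tert-butyldimethylsilyl)oxy]cyclopent-2-en-1-yl acetate
Conditions: TBSCl, imidazole, DMF, rt
Reagents that add atoms: tert-butyldimethylsilyl chloride, CC(C)(C)[Si](C)(C)Cl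
Why: Standard silylation protects the carbinol that becomes the C3 oxygen and later the stereodirecting group.

Step 8
Reactants: 11 (1R,4S)-4-[(tert-butyldimethylsilyl)oxy]cyclopent-2-en-1-yl acetate
Product: 12 (1R,4S)-4-[(tert-butyldimethylsilyl)oxy]cyclopent-2-en-1-ol
Conditions: K2CO3, MeOH, 0 °C → rt
Reagents that add atoms: none
Why: Methanolysis removes the acetate while the secondary TBS ether is stable to carbonate.

Step 9
Reactants: 12 (1R,4S)-4-[(tert-butyldimethylsilyl)oxy]cyclopent-2-en-1-ol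
Product: 13 (4S)-4-[(tert-butyldimethylsilyl)oxy]cyclopent-2-en-1-one
Conditions: Dess–Martin periodinane, NaHCO3, CH2Cl2, 0 °C → rt
Reagents that add atoms: none
Why: Dess–Martin oxidation of the allylic alcohol under buffered conditions gives the enone without β-elimination of the silyloxy group.

Step 10
Reactants: 13 (4S)-4-[(tert-butyldimethylsilyl)oxy]cyclopent-2-en-1-one
Product: 14 tert-butyldimethyl{[(1S,2S)-2-methyl-4-[(trimethylsilyl)oxy]cyclopent-3-en-1-yl]oxy}silane
Conditions: MeLi, CuI, Et2O, −30 °C; TMSCl, then 13, THF, −78 °C; Et3N, pentane work-up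
Reagents that add atoms: lithium dimethylcuprate, [Li+].C[Cu-]C; chlorotrimethylsilane, C[Si](C)(C)Cl
Why: Gilman conjugate addition places the future C2 methyl trans to the silyloxy group, and in-situ silyl trapping fixes the enolate regiochemistry and prevents siloxide elimination.

Step 11
Reactants: 14 tert-butyldimethyl{[(1S,2S)-2-methyl-4-[(trimethylsilyl)oxy]cyclopent-3-en-1-yl]oxy}silane
Product: 15 (4S)-4-[(tert-butyldimethylsilyl)oxy]-3-methylcyclopent-2-en-1-one
Conditions: Pd(OAc)2 (1.05 equiv), MeCN, rt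
Reagents that add atoms: none
Why: Saegusa–Ito oxidation regenerates the enone through a palladium enolate whose only β-hydrogen is on the methyl-bearing carbon, giving zerovalent palladium and leaving the silyloxy stereocentre intact.

Step 12
Reactants: 15 (4S)-4-[(tert-butyldimethylsilyl)oxy]-3-methylcyclopent-2-en-1-one
Product: 16 (1R,4S)-4-[(tert-butyldimethylsilyl)oxy]-1-{[dimethyl(propan-2-yloxy)silyl]methyl}-3-methylcyclopent-2-en-1-ol
Conditions: (iPrO)Me2SiCH2MgCl (preformed, THF), CeCl3, THF, −78 → 0 °C; aq NH4Cl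
Reagents that add atoms: {[dimethyl(propan-2-yloxy)silyl]methyl}magnesium chloride, CC(C)O[Si](C)(C)C[Mg]Cl
Why: Cerium-mediated Grignard 1,2-addition (Tamao hydroxymethyl anion equivalent) occurs on the face anti to the bulky silyloxy group, setting the C15 quaternary carbinol with oxygen cis to the silyl ether.

Step 13
Reactants: 16 (1R,4S)-4-[(tert-butyldimethylsilyl)oxy]-1-{[dimethyl(propan-2-yloxy)silyl]methyl}-3-methylcyclopent-2-en-1-ol
Product: 17 (1R,4S)-4-[(tert-butyldimethylsilyl)oxy]-1-(hydroxymethyl)-3-methylcyclopent-2-en-1-ol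
Conditions: 30% H2O2, KF, KHCO3, MeOH/THF (1:1), rt
Reagents that add atoms: hydrogen peroxide, OO
Why: Tamao–Kumada oxidation converts the C–Si bond into C–OH with retention, under conditions that avoid Peterson elimination and spare the TBS ether.

Step 14
Reactants: 17 (1R,4S)-4-[(tert-butyldimethylsilyl)oxy]-1-(hydroxymethyl)-3-methylcyclopent-2-en-1-ol
Product: 18 (1R,4S)-4-[(tert-butyldimethylsilyl)oxy]-3-methyl-1-[(triethylsilyl)oxy]-1-{[(triethylsilyl)oxy]methyl}cyclopent-2-ene
Conditions: TESOTf (2.5 equiv), 2,6-lutidine, CH2Cl2, −78 → 0 °C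
Reagents that add atoms: triethylsilyl trifluoromethanesulfonate, CC[Si](CC)(CC)OS(=O)(=O)C(F)(F)F
Why: The silyl triflate silylates both the primary and the hindered tertiary alcohol, so C15–O is masked before the aldehyde is made.

Step 15
Reactants: 18 (1R,4S)-4-[(tert-butyldimethylsilyl)oxy]-3-methyl-1-[(triethylsilyl)oxy]-1-{[(triethylsilyl)oxy]methyl}cyclopent-2-ene
Product: 19 (1R,4S)-4-[(tert-butyldimethylsilyl)oxy]-3-methyl-1-[(triethylsilyl)oxy]cyclopent-2-ene-1-carbaldehyde
Conditions: (COCl)2, DMSO, CH2Cl2, −78 → −40 °C; Et3N, → 0 °C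
Reagents that add atoms: none
Why: Under Swern conditions a primary TES ether is cleaved and oxidised directly to the aldehyde while tertiary TES and secondary TBS ethers survive, giving the non-enolisable C14 aldehyde.

Step 16
Reactants: 19 (1R,4S)-4-[(tert-butyldimethylsilyl)oxy]-3-methyl-1-[(triethylsilyl)oxy]cyclopent-2-ene-1-carbaldehyde
Product: 21 (1R,2R)-1-[(1R,4S)-4-[(tert-butyldimethylsilyl)oxy]-3-methyl-1-[(triethylsilyl)oxy]cyclopent-2-en-1-yl]-2-methylbut-3-en-1-ol, via borinate ester 20 (not isolated)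
Conditions: (E)-but-2-ene, n-BuLi, KOtBu, THF, −78 → −45 °C; (+)-Ipc2BOMe [from (−)-α-pinene], −78 °C; BF3·OEt2; 19, −78 °C; then NaOH, 30% H2O2, rt
Reagents that add atoms: B-[(E)-but-2-en-1-yl]diisopinocampheylborane, made in the flask from (E)-but-2-ene (C/C=C/C), C/C=C/CB([C@H]1C[C@H]2C[C@@H]([C@@H]1C)C2(C)C)[C@H]1C[C@H]2C[C@@H]([C@@H]1C)C2(C)C
Why: Brown crotylation (carbonyl allylation) through a chair transition state gives the anti adduct from the E-reagent with Re-face attack under reagent control, setting (13R).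

Step 17
Reactants: 21 (1R,2R)-1-[(1R,4S)-4-[(tert-butyldimethylsilyl)oxy]-3-methyl-1-[(triethylsilyl)oxy]cyclopent-2-en-1-yl]-2-methylbut-3-en-1-ol
Product: 22 (1R,4S)-1-[(1R,2R)-1-hydroxy-2-methylbut-3-en-1-yl]-3-methylcyclopent-2-ene-1,4-diol
Conditions: Bu4NF, THF, 0 °C → rt; aq NH4Cl
Reagents that add atoms: none
Why: Fluoride removes both silyl ethers in one operation so that the oxygens can be re-differentiated by ring size in the next step.

Step 18
Reactants: 22 (1R,4S)-1-[(1R,2R)-1-hydroxy-2-methylbut-3-en-1-yl]-3-methylcyclopent-2-ene-1,4-diol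
Product: 23 (4R,5R,8S)-4-[(2R)-but-3-en-2-yl]-2,2,7-trimethyl-1,3-dioxaspiro[4.4]non-6-en-8-ol
Conditions: 2,2-dimethoxypropane, PPTS (cat.), CH2Cl2, rt
Reagents that add atoms: 2,2-dimethoxypropane, COC(C)(C)OC
Why: Acid-catalysed transketalisation selects the vicinal C14/C15 diol (five-membered dioxolane) over the strained bridged 1,3-acetal, leaving only the C3 allylic alcohol free.

Step 19
Reactants: 23 (4R,5R,8S)-4-[(2R)-but-3-en-2-yl]-2,2,7-trimethyl-1,3-dioxaspiro[4.4]non-6-en-8-ol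
Product: 24 (4R,5R)-4-[(2R)-but-3-en-2-yl]-2,2,7-trimethyl-1,3-dioxaspiro[4.4]non-6-en-8-one
Conditions: Dess–Martin periodinane, NaHCO3, CH2Cl2, rt
Reagents that add atoms: none
Why: Oxidation of the allylic alcohol gives the 2-methylcyclopentenone with C15–O already tied up, so no retro-aldol ring opening can scramble C15.

**Union and endgame**

Step 20
Reactants: 24 (4R,5R)-4-[(2R)-but-3-en-2-yl]-2,2,7-trimethyl-1,3-dioxaspiro[4.4]non-6-en-8-one; 9 (2S,5S)-2-methyl-5-(2-methylbut-3-en-2-yl)oxolane-2-carbaldehyde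
Product: 26 (4R,5S)-4-[(2R)-but-3-en-2-yl]-9-{hydroxy[(2S,5S)-2-methyl-5-(2-methylbut-3-en-2-yl)oxolan-2-yl]methyl}-2,2,7-trimethyl-1,3-dioxaspiro[4.4]non-6-en-8-one (diastereomer mixture at C4 and C5), via lithium enolate 25 (not isolated)
Conditions: LiN(iPr)2, THF, −78 °C, 30 min; 9, −78 °C, 1 h; AcOH/THF quench at −78 °C
Reagents that add atoms: none
Why: Intermolecular aldol addition of the only possible enolate of 24 (C4; C15 is quaternary and siloxide-type elimination would give an antiaromatic cyclopentadienone) to the non-enolisable aldehyde 9 forms the C4–C5 bond, and both new stereocentres are erased in step 23.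

Step 21
Reactants: 26 aldol adduct (diastereomer mixture)
Product: 27 (6S,9S,11E,13R,14R,15S)-5-hydroxy-14,15-(isopropylidenedioxy)-6,9-epoxyjatropha-1,11-dien-3-one (mixture at C4 and C5; any 11Z isomer converges in step 22)
Conditions: second-generation Grubbs catalyst RuCl2(=CHPh)(PCy3)(SIMes) (10 mol %), 1,4-benzoquinone (20 mol %), toluene (1 mM), 80 °C
Reagents that add atoms: none
Why: Ring-closing metathesis of the two terminal vinyl groups closes the twelve-membered carbocycle with loss of ethene, the trisubstituted enone olefin being metathesis-inert.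

Step 22
Reactants: 27 macrocyclic dienone
Product: 28 (6S,9S,13R,14R,15S)-5-hydroxy-14,15-(isopropylidenedioxy)-6,9-epoxyjatroph-1-en-3-one (mixture at C4 and C5)
Conditions: H2 (1 atm), RhCl(PPh3)3 (20 mol %), benzene/EtOH (1:1), rt
Reagents that add atoms: none
Why: Homogeneous hydrogenation with Wilkinson's catalyst reduces the disubstituted C11=C12 olefin and leaves the trisubstituted conjugated ring olefin, as in the selective reduction of carvone.

Step 23
Reactants: 28 saturated macrocyclic aldol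
Product: 30 (4E,6S,9S,13R,14R,15S)-14,15-(isopropylidenedioxy)-6,9-epoxyjatropha-1,4-dien-3-one, via C5 mesylate 29 (not isolated)
Conditions: MsCl, Et3N, CH2Cl2, 0 °C; then DBU, 0 °C → rt
Reagents that add atoms: none
Why: E1cB elimination of the β-mesyloxy ketone through the C3 enolate gives the cross-conjugated dienone, and the bridged medium ring is expected to favour the in-ring cis (4E) geometry.

Step 24
Reactants: 30 dienone acetonide
Product: 31 (4E,6S,9S,13R,14R,15S)-14,15-dihydroxy-6,9-epoxyjatropha-1,4-dien-3-one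
Conditions: AcOH/H2O (4:1), 50 °C
Reagents that add atoms: none
Why: Mild acid hydrolysis removes the acetonide; the dienone, oxolane and the electron-poor allylic C15 carbinol tolerate these conditions.

Step 25
Reactants: 31 diol
Product: 32 (4E,6S,9S,13R,15S)-15-hydroxy-6,9-epoxyjatropha-1,4-diene-3,14-dione
Conditions: IBX, DMSO, rt
Reagents that add atoms: none
Why: IBX oxidises the secondary C14 carbinol of a 1,2-diol to the α-ketol without glycol cleavage and under neutral conditions that do not epimerise the now α-positioned C13.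

Step 26
Reactants: 32 α-hydroxy ketone
Product: 33 (4E,6S,9S,13R,15S)-15-acetoxy-6,9-epoxyjatropha-1,4-diene-3,14-dione (target)
Conditions: Ac2O, DMAP, Et3N, CH2Cl2, rt → 35 °C
Reagents that add atoms: acetic anhydride, CC(=O)OC(C)=O
Why: DMAP-catalysed acylation (Steglich-type) esterifies the tertiary C15 alcohol, which cannot undergo retro-aldol because C4 is sp2.

**Compound list**

1 | geranyl acetate | CC(C)=CCC/C(C)=C/COC(C)=O | starting material
2 | (2E)-5-(3,3-dimethyloxiran-2-yl)-3-methylpent-2-en-1-yl acetate | CC(=O)OC/C=C(\C)CCC1OC1(C)C | intermediate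
3 | (2E)-3-methyl-6-oxohex-2-en-1-yl acetate | CC(=O)OC/C=C(\C)CCC=O | intermediate
4 | O-diisopinocampheylborinate of 5 | CC(=O)OC/C=C(\C)CC[C@H](OB([C@H]1C[C@H]2C[C@@H]([C@@H]1C)C2(C)C)[C@H]1C[C@H]2C[C@@H]([C@@H]1C)C2(C)C)C(C)(C)C=C | intermediate (not isolated)
5 | (2E,6S)-6-hydroxy-3,7,7-trimethylnona-2,8-dien-1-yl acetate | CC(=O)OC/C=C(\C)CC[C@H](O)C(C)(C)C=C | intermediate
6 | (2E,6S)-3,7,7-trimethylnona-2,8-diene-1,6-diol | OC/C=C(\C)CC[C@H](O)C(C)(C)C=C | intermediate
7 | (3S)-1-[(2R,3R)-3-(hydroxymethyl)-2-methyloxiran-2-yl]-4,4-dimethylhex-5-en-3-ol | OC[C@H]1O[C@]1(C)CC[C@H](O)C(C)(C)C=C | intermediate (not isolated)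
8 | (1R)-1-[(2S,5S)-2-methyl-5-(2-methylbut-3-en-2-yl)oxolan-2-yl]ethane-1,2-diol | OC[C@@H](O)[C@]1(C)CC[C@H](O1)C(C)(C)C=C | intermediate
9 | (2S,5S)-2-methyl-5-(2-methylbut-3-en-2-yl)oxolane-2-carbaldehyde (East fragment) | O=C[C@]1(C)CC[C@H](O1)C(C)(C)C=C | intermediate
10 | (1S,4R)-cis-4-acetoxycyclopent-2-en-1-ol | CC(=O)O[C@H]1C=C[C@@H](O)C1 | starting material
11 | (1R,4S)-4-[(tert-butyldimethylsilyl)oxy]cyclopent-2-en-1-yl acetate | CC(=O)O[C@H]1C=C[C@@H](O[Si](C)(C)C(C)(C)C)C1 | intermediate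
12 | (1R,4S)-4-[(tert-butyldimethylsilyl)oxy]cyclopent-2-en-1-ol | O[C@H]1C=C[C@@H](O[Si](C)(C)C(C)(C)C)C1 | intermediate
13 | (4S)-4-[(tert-butyldimethylsilyl)oxy]cyclopent-2-en-1-one | O=C1C=C[C@@H](O[Si](C)(C)C(C)(C)C)C1 | intermediate
14 | tert-butyldimethyl{[(1S,2S)-2-methyl-4-[(trimethylsilyl)oxy]cyclopent-3-en-1-yl]oxy}silane | C[C@H]1C=C(O[Si](C)(C)C)C[C@@H]1O[Si](C)(C)C(C)(C)C | intermediate
15 | (4S)-4-[(tert-butyldimethylsilyl)oxy]-3-methylcyclopent-2-en-1-one | O=C1C=C(C)[C@@H](O[Si](C)(C)C(C)(C)C)C1 | intermediate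
16 | (1R,4S)-4-[(tert-butyldimethylsilyl)oxy]-1-{[dimethyl(propan-2-yloxy)silyl]methyl}-3-methylcyclopent-2-en-1-ol | CC(C)O[Si](C)(C)C[C@]1(O)C=C(C)[C@@H](O[Si](C)(C)C(C)(C)C)C1 | intermediate
17 | (1R,4S)-4-[(tert-butyldimethylsilyl)oxy]-1-(hydroxymethyl)-3-methylcyclopent-2-en-1-ol | OC[C@]1(O)C=C(C)[C@@H](O[Si](C)(C)C(C)(C)C)C1 | intermediate
18 | (1R,4S)-4-[(tert-butyldimethylsilyl)oxy]-3-methyl-1-[(triethylsilyl)oxy]-1-{[(triethylsilyl)oxy]methyl}cyclopent-2-ene | CC[Si](CC)(CC)OC[C@]1(O[Si](CC)(CC)CC)C=C(C)[C@@H](O[Si](C)(C)C(C)(C)C)C1 | intermediate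
19 | (1R,4S)-4-[(tert-butyldimethylsilyl)oxy]-3-methyl-1-[(triethylsilyl)oxy]cyclopent-2-ene-1-carbaldehyde | O=C[C@]1(O[Si](CC)(CC)CC)C=C(C)[C@@H](O[Si](C)(C)C(C)(C)C)C1 | intermediate
20 | O-diisopinocampheylborinate of 21 | C=C[C@@H](C)[C@@H](OB([C@H]1C[C@H]2C[C@@H]([C@@H]1C)C2(C)C)[C@H]1C[C@H]2C[C@@H]([C@@H]1C)C2(C)C)[C@]1(O[Si](CC)(CC)CC)C=C(C)[C@@H](O[Si](C)(C)C(C)(C)C)C1 | intermediate (not isolated)
21 | (1R,2R)-1-[(1R,4S)-4-[(tert-butyldimethylsilyl)oxy]-3-methyl-1-[(triethylsilyl)oxy]cyclopent-2-en-1-yl]-2-methylbut-3-en-1-ol | C=C[C@@H](C)[C@@H](O)[C@]1(O[Si](CC)(CC)CC)C=C(C)[C@@H](O[Si](C)(C)C(C)(C)C)C1 | intermediate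
22 | (1R,4S)-1-[(1R,2R)-1-hydroxy-2-methylbut-3-en-1-yl]-3-methylcyclopent-2-ene-1,4-diol | C=C[C@@H](C)[C@@H](O)[C@]1(O)C=C(C)[C@@H](O)C1 | intermediate
23 | (4R,5R,8S)-4-[(2R)-but-3-en-2-yl]-2,2,7-trimethyl-1,3-dioxaspiro[4.4]non-6-en-8-ol | C=C[C@@H](C)[C@H]1OC(C)(C)O[C@]12C=C(C)[C@@H](O)C2 | intermediate
24 | (4R,5R)-4-[(2R)-but-3-en-2-yl]-2,2,7-trimethyl-1,3-dioxaspiro[4.4]non-6-en-8-one (West fragment) | C=C[C@@H](C)[C@H]1OC(C)(C)O[C@]12C=C(C)C(=O)C2 | intermediate
25 | lithium enolate of 24 (C3–O enolate, C3=C4) | C=C[C@@H](C)[C@H]1OC(C)(C)O[C@]12C=C(C)C([O-])=C2.[Li+] | intermediate (not isolated)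
26 | (4R,5S)-4-[(2R)-but-3-en-2-yl]-9-{hydroxy[(2S,5S)-2-methyl-5-(2-methylbut-3-en-2-yl)oxolan-2-yl]methyl}-2,2,7-trimethyl-1,3-dioxaspiro[4.4]non-6-en-8-one (mixture at C4/C5) | C=C[C@@H](C)[C@H]1OC(C)(C)O[C@]12C=C(C)C(=O)C2C(O)[C@]1(C)CC[C@H](O1)C(C)(C)C=C | intermediate
27 | (6S,9S,11E,13R,14R,15S)-5-hydroxy-14,15-(isopropylidenedioxy)-6,9-epoxyjatropha-1,11-dien-3-one (mixture at C4/C5) | CC1(C)O[C@@]23C=C(C)C(=O)C2C(O)[C@]2(C)CC[C@H](O2)C(C)(C)/C=C/[C@@H](C)[C@H]3O1 | intermediate
28 | (6S,9S,13R,14R,15S)-5-hydroxy-14,15-(isopropylidenedioxy)-6,9-epoxyjatroph-1-en-3-one (mixture at C4/C5) | CC1(C)O[C@@]23C=C(C)C(=O)C2C(O)[C@]2(C)CC[C@H](O2)C(C)(C)CC[C@@H](C)[C@H]3O1 | intermediate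
29 | C5 methanesulfonate of 28 | CC1(C)O[C@@]23C=C(C)C(=O)C2C(OS(C)(=O)=O)[C@]2(C)CC[C@H](O2)C(C)(C)CC[C@@H](C)[C@H]3O1 | intermediate (not isolated)
30 | (4E,6S,9S,13R,14R,15S)-14,15-(isopropylidenedioxy)-6,9-epoxyjatropha-1,4-dien-3-one | CC1(C)O[C@@]23C=C(C)C(=O)/C2=C/[C@]2(C)CC[C@H](O2)C(C)(C)CC[C@@H](C)[C@H]3O1 | intermediate
31 | (4E,6S,9S,13R,14R,15S)-14,15-dihydroxy-6,9-epoxyjatropha-1,4-dien-3-one | O[C@@]12C=C(C)C(=O)/C1=C/[C@]1(C)CC[C@H](O1)C(C)(C)CC[C@@H](C)[C@H]2O | intermediate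
32 | (4E,6S,9S,13R,15S)-15-hydroxy-6,9-epoxyjatropha-1,4-diene-3,14-dione | O[C@@]12C=C(C)C(=O)/C1=C/[C@]1(C)CC[C@H](O1)C(C)(C)CC[C@@H](C)C2=O | intermediate
33 | (4E,6S,9S,13R,15S)-15-acetoxy-6,9-epoxyjatropha-1,4-diene-3,14-dione | CC(=O)O[C@@]12C=C(C)C(=O)/C1=C/[C@]1(C)CC[C@H](O1)C(C)(C)CC[C@@H](C)C2=O | target

**Totals**

Total step count: 26 (East fragment 6, West fragment 13, union and endgame 7).
Longest linear sequence: 20 steps (10 → 33, steps 7–19 and 20–26).

**Three steps most likely to fail**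

Step 21 (ring-closing metathesis of a diastereomer mixture at two branched vinyl groups, one of them neopentylic).

Step 22 (hydrogenation of a hindered disubstituted olefin in the presence of the enone). Fallback: take the ketone out of conjugation before reducing. Setting out from 27, Luche reduction (NaBH4, CeCl3·7H2O, MeOH) gives the macrocyclic allylic alcohol (6S,9S,11E,13R,14R,15S)-14,15-(isopropylidenedioxy)-6,9-epoxyjatropha-1,11-diene-3,5-diol F1. Its C11=C12 bond can then be reduced more forcefully (diimide from 2-nitrobenzenesulfonyl hydrazide/Et3N, or H2/RhCl(PPh3)3 under pressure) with no conjugate reduction possible, giving (6S,9S,13R,14R,15S)-14,15-(isopropylidenedioxy)-6,9-epoxyjatroph-1-ene-3,5-diol F2. MnO2 reoxidises only the allylic C3 carbinol and the route is rejoined at 28.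

Step 23 (E1cB elimination: the C4=C5 geometry is not guaranteed, and the hindered C5 alcohol may mesylate slowly). Fallback: do not rely on kinetic control of the elimination but correct the geometry afterwards by equilibration. Setting out from 28, any dehydration (for example Burgess reagent, a syn-elimination under neutral conditions) that delivers the geometric isomer (4Z,6S,9S,13R,14R,15S)-14,15-(isopropylidenedioxy)-6,9-epoxyjatropha-1,4-dien-3-one F3, alone or mixed with 30, is followed by reversible thiolate conjugate addition (PhSH cat., Et3N) or iodine/light. This equilibrates F3 to the in-ring cis isomer and comes back to the route at 30.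

**Further compounds**

F1 | step 22 | (6S,9S,11E,13R,14R,15S)-14,15-(isopropylidenedioxy)-6,9-epoxyjatropha-1,11-diene-3,5-diol (mixture at C3, C4, C5) | CC1(C)O[C@@]23C=C(C)C(O)C2C(O)[C@]2(C)CC[C@H](O2)C(C)(C)/C=C/[C@@H](C)[C@H]3O1
F2 | step 22 | (6S,9S,13R,14R,15S)-14,15-(isopropylidenedioxy)-6,9-epoxyjatroph-1-ene-3,5-diol (mixture at C3, C4, C5) | CC1(C)O[C@@]23C=C(C)C(O)C2C(O)[C@]2(C)CC[C@H](O2)C(C)(C)CC[C@@H](C)[C@H]3O1
F3 | step 23 | (4Z,6S,9S,13R,14R,15S)-14,15-(isopropylidenedioxy)-6,9-epoxyjatropha-1,4-dien-3-one | CC1(C)O[C@@]23C=C(C)C(=O)/C2=C\[C@]2(C)CC[C@H](O2)C(C)(C)CC[C@@H](C)[C@H]3O1
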